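Over the 5.0 min of this flask, each molecule of G or Z faces a race. X, with the single-handed catalyst L, may turn it into product (G into E, Z into J), or it may first flip into its mirror image.

| flask | G | Z | X | L | remark | time |
|---|---|---|---|---|---|---|
| summer | 0.028 M | 0.028 M | 0.060 M (fed, over 40 s) | 92 µM | run made earlier |  |
| winter | 0.044 M | 0.044 M | 0.060 M (fed, over 40 s) | 92 µM | run made earlier |  |
| spring | 0.020 M | 0.020 M | 0.12 M (fed, over 40 s) | 92 µM | run made earlier |  |
| flask | 0.020 M | 0.020 M | 0.0600 M (fed, over 40 s) | 92 µM |  | 5.0 min |

- summer (time / min: E / %, J / %, G / %): 1.00: 12.0, 6.9, 38.2; 2.00: 21.9, 13.5, 28.8; 3.00: 29.3, 17.4, 22.7; 4.00: 34.5, 20.9, 20.2; 5.00: 38.4, 23.7, 17.5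
- winter (time / min: E / %, J / %, G / %): 0.417: 3.0, 1.8, 47.3; 0.833: 9.0, 5.1, 42.3; 1.33: 16.1, 8.2, 36.2; 2.50: 23.8, 13.8, 28.1; 5.00: 32.4, 19.5, 21.5
- spring (time / min: E / %, J / %, G / %): 0.417: 3.7, 2.9, 43.9; 0.833: 17.9, 10.7, 32.6; 1.33: 29.2, 18.2, 22.7; 2.50: 41.1, 28.9, 11.0; 5.00: 51.8, 38.4, 3.2

(each reading ± 0.5 percentage points)

- E and J together, in percent of the G and Z charged together, at 5.0 min
- excess of E over J in the product at 5.0 min
- whether the exchange between G and Z keeps pace with the reaction: how far the product's excess at 5.0 min gets from its value without exchange to its value with instant exchange (above 80% keeps pace, below 20% hardly takes part, else lags behind)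

- L is single-handed; G and Z are mirror images of each other, charged as a racemate, each of them at the stated concentration
- an excess is below zero if the other one leads

Turn the question round: what would the numbers have to be for the exchange to keep pace, or to hardly take part? My reckoning starts from the summer run, which has this flask's charges of X and L. Between 1.00 min and 2.00 min there, G and Z together fall with an apparent first-order slope k_r of 0.227 min⁻¹. This is a local reading and no true constant, since the charge of X, 0.060 M, stands close to that of G and Z together, 0.0560 M. At 5.00 min, G and E together stand 5.9 percentage points above the half charged. Setting that gain against the gap of Z over G, summed over the run with Z taken as what remains of the charge, gives a flip constant k_x of 0.234 min⁻¹.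

Their ratio comes to 0.973: this is the race number ρ, the reaction slope over the flip constant. A molecule flips first with a chance of one over one plus ρ, here 50.7%, and I take that as a rough share of the way to the excess with instant exchange. Keeping pace, as a dynamic kinetic resolution does, needs a share above 80%, so ρ below 0.250. Hardly taking part needs a share below 20%, so ρ above 4.00. The ρ from the summer run, which I carry over to this flask, lies between the two, so I expect the exchange to lag.

The forecast gives 66.3% of product, an excess of 20.5% and the verdict lags behind, on the grounds that “G and Z do exchange” at 0.2 to 0.3 per minute, stepped through the flask.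

This flask gives 66.5% of product and an excess of 21.5%, which is 41% of the way, so the verdict is lags behind.

    G ⇌ Z (k = 0.00370 s⁻¹)
    X ⇌ Q (K = 0.140, k = 4.40 × 10⁻⁴ s⁻¹)
    E ⇌ J (k = 1.20 × 10⁻⁴ s⁻¹)
    X + L + Z → L + J (k = 750 M⁻² s⁻¹)
    X + L + G → L + E (k = 1400 M⁻² s⁻¹)

Now cut L to 2.3 × 10⁻⁵ M, with the other charges as in the recipe, and let k_r follow L. The race number becomes 0.243, just under the line of 0.250 for keeping pace. That neighbouring flask gives 29.5% of product, less than this flask, and its excess stands at 26.6%, higher than this flask's 21.5%.

The data stem from a simulated flask with constants of no real substance; scatter was added.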